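**Retrosynthetic overview**

1. Locants: ring C1 = stereocentre, C2 = methyl-bearing alkene carbon, C3 = alkene CH, C4/C5 = CH2, C6 = CMe2; C1' = first side-chain carbon. Last disconnections: the ester C–O bond (α-linolenic acid + C20 alcohol), then C1'–C2' (alkylation of an (S)-α-cyclogeranyl sulfone with a geraniol-derived E,E-allylic bromide; the sulfonyl group is removed afterwards).
2. The C1–C1' bond and the C1 stereocentre come from a suprafacial decarboxylative Claisen shift of a tosylacetate hung on a C3–O bond. This C–O bond is absent from the target; it is installed on purpose by enantioselective ketone reduction, steers C1' to one face of C1, and is cleaved in the same event, which also places the double bond at C2=C3.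
3. The C3 carbonyl needed for this comes by carbonyl transposition from a 1,3-dione, so the only ring (C1–C6) is made first, at the 1,3-dione oxidation level.
4. Ring formation: one-flask Michael–Claisen annulation of 2-methylpentan-3-one with methyl acrylate; the Michael step makes C5–C6, the Claisen step closes the ring by forming C2–C3.
5. Enabling feature: C2 lies between C1 and C3, and C6 is quaternary; with oxygen on C1 and C3, C2 is the only enolisable carbon next to the ketone once C6 is built, so closure can only join C2 to C3 and is pulled through by the stabilised diketonate. Ring order: a single ring, formed in step 1.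

Key step: step 1

Remark: the single stereocentre of the target is (S); 2-tosylacetic acid, geraniol, α-linolenic acid and the oxazaborolidine catalyst are taken as commercial.

**Route**

Step 1
Reactants: 1 2-methylpentan-3-one; 2 methyl prop-2-enoate (methyl acrylate)
Product: 4 2,4,4-trimethylcyclohexane-1,3-dione, via Michael adduct 3 (not isolated)
Conditions: KOt-Bu (2 equiv), THF, 0 °C to rt (1 and 2 added together slowly); then 1 M HCl
Reagents that add atoms: none
Why: Michael–Claisen annulation: KOt-Bu generates the more substituted enolate of 1 at the isopropyl carbon, which adds to 2 and sets the quaternary C6 and the C5–C6 bond, after which the ketone of adduct 3 has a single enolisable position, the ethyl CH2 (C2), whose enolate attacks the ester carbonyl (C3) and expels methoxide, closing the six-membered ring at C2–C3 in a 6-(enolendo)-exo-trig Claisen (Dieckmann-type) condensation. The closest known reaction is the one-flask preparation of 4,4-dimethylcyclohexane-1,3-dione from 3-methylbutan-2-one and an acrylate ester under the same conditions. The sequence should be driven to completion by deprotonation of the product at C2 to the stabilised 1,3-diketonate. No configurationally relevant stereocentre is formed, because C2 is enolised here and ends as an sp2 carbon in the target. The selectivity needed is regiochemical (which alpha-carbon adds to the acrylate and which one closes the ring), and the substrate secures it: the alternative sequence (Michael addition at the ethyl carbon, closure from the isopropyl carbon) can only give a non-enolisable 2,2-disubstituted dione that reverts by retro-Claisen cleavage, so the reversible steps should funnel material to 4.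

Step 2
Reactants: 4 2,4,4-trimethylcyclohexane-1,3-dione
Product: 5 3-(2-methylpropoxy)-2,6,6-trimethylcyclohex-2-en-1-one
Conditions: i-BuOH, TsOH·H2O (cat.), toluene, reflux, Dean–Stark trap
Reagents that add atoms: 2-methylpropan-1-ol, CC(C)CO
Why: Acid-catalysed enol etherification of an unsymmetrical cyclic 1,3-dione under equilibrating conditions should place the alkoxy group on the oxygen remote from the quaternary carbon (C3–O), since the other regioisomer would put it next to the gem-dimethyl group; any minor regioisomer would be removed by chromatography.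

Step 3
Reactants: 5 3-(2-methylpropoxy)-2,6,6-trimethylcyclohex-2-en-1-one
Product: 7 2,4,4-trimethylcyclohex-2-en-1-one, via allylic alcohol 6 (not isolated)
Conditions: LiAlH4, Et2O, 0 °C; then 2 M HCl, rt
Reagents that add atoms: water, O
Why: Stork–Danheiser enone transposition: 1,2-hydride addition to the vinylogous ester carbonyl, then acid hydrolysis of the enol ether with loss of water, should move the carbonyl to C3 and the double bond to C1=C2, which deletes the C1 oxygen and keeps the C3 oxygen as the handle for stereocontrol.

Step 4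
Reactants: 7 2,4,4-trimethylcyclohex-2-en-1-one
Product: 8 (1R)-2,4,4-trimethylcyclohex-2-en-1-ol
Conditions: (S)-2-methyl-CBS-oxazaborolidine (0.2 equiv), BH3·SMe2, THF, −20 °C; MeOH quench, aqueous work-up
Reagents that add atoms: none
Why: Corey–Bakshi–Shibata reduction: the ketone should bind the oxazaborolidine boron anti to the larger 2-methylalkenyl flank and take hydride from the coordinated borane on one face, which with the (S)-catalyst is expected to give the (R)-carbinol (same sense as acetophenone to (R)-1-phenylethanol); this is the only step that introduces absolute configuration.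

Step 5
Reactants: 8 (1R)-2,4,4-trimethylcyclohex-2-en-1-ol; 9 2-(4-methylbenzenesulfonyl)acetic acid (tosylacetic acid)
Product: 10 (1R)-2,4,4-trimethylcyclohex-2-en-1-yl 2-(4-methylbenzenesulfonyl)acetate
Conditions: DCC, DMAP (cat.), CH2Cl2, 0 °C to rt
Reagents that add atoms: none
Why: Steglich esterification of a secondary allylic alcohol breaks no bond at the carbinol carbon, so the (R)-configuration is retained and the ester oxygen becomes the temporary tether for the next step.

Step 6
Reactants: 10 (1R)-2,4,4-trimethylcyclohex-2-en-1-yl 2-(4-methylbenzenesulfonyl)acetate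
Product: 13 1-methyl-4-{[(1S)-2,6,6-trimethylcyclohex-2-en-1-yl]methanesulfonyl}benzene, via silyl ketene acetal 11 (not isolated), via silyl ester 12 (not isolated)
Conditions: N,O-bis(trimethylsilyl)acetamide (0.1 equiv), KOAc (0.1 equiv), toluene, 110 °C
Reagents that add atoms: none
Why: Decarboxylative Claisen rearrangement (Ireland–Claisen type) of an allylic sulfonylacetate: catalytic silylation gives the silyl ketene acetal, the suprafacial [3,3]-sigmatropic shift across the cyclohexene should deliver the sulfonyl-bearing carbon to C1 on the face that carried the C3–O bond and move the double bond to C2=C3, and acetate-triggered desilylation with loss of CO2 leaves the sulfone, so the C3 stereocentre is transferred to C1 as (S) while the temporary C3–O bond is cleaved.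

Step 7
Reactants: 14 geraniol, (2E)-3,7-dimethylocta-2,6-dien-1-ol
Product: 15 tert-butyl{[(2E)-3,7-dimethylocta-2,6-dien-1-yl]oxy}dimethylsilane
Conditions: TBSCl, imidazole, DMF, rt
Reagents that add atoms: tert-butyl(chloro)dimethylsilane (TBSCl), CC(C)(C)[Si](C)(C)Cl
Why: Imidazole-promoted silylation of a primary allylic alcohol is routine and leaves the E-trisubstituted alkene untouched.

Step 8
Reactants: 15 tert-butyl{[(2E)-3,7-dimethylocta-2,6-dien-1-yl]oxy}dimethylsilane
Product: 16 (2E,6E)-8-{[tert-butyl(dimethyl)silyl]oxy}-2,6-dimethylocta-2,6-dien-1-ol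
Conditions: SeO2 (cat.), t-BuOOH, salicylic acid (cat.), CH2Cl2, rt
Reagents that add atoms: tert-butyl hydroperoxide, CC(C)(C)OO
Why: Selenium dioxide allylic oxidation (Riley oxidation; ene reaction followed by [2,3]-sigmatropic shift) is known to hydroxylate the E-methyl group of the distal, more electron-rich trisubstituted alkene of geranyl derivatives with retention of E geometry, the proximal alkene being deactivated by its allylic oxygen.

Step 9
Reactants: 16 (2E,6E)-8-{[tert-butyl(dimethyl)silyl]oxy}-2,6-dimethylocta-2,6-dien-1-ol
Product: 17 tert-butyl{[(2E,6E)-8-bromo-3,7-dimethylocta-2,6-dien-1-yl]oxy}dimethylsilane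
Conditions: CBr4, PPh3, CH2Cl2, −20 to 0 °C
Reagents that add atoms: tetrabromomethane, BrC(Br)(Br)Br
Why: Appel reaction: SN2 displacement of the primary allylic alkoxyphosphonium ion by bromide at low temperature should proceed without allylic transposition or loss of alkene geometry, and the neutral conditions spare the silyl ether.

Step 10
Reactants: 13 1-methyl-4-{[(1S)-2,6,6-trimethylcyclohex-2-en-1-yl]methanesulfonyl}benzene; 17 tert-butyl{[(2E,6E)-8-bromo-3,7-dimethylocta-2,6-dien-1-yl]oxy}dimethylsilane
Product: 19 tert-butyl{[(2E,6E)-3,7-dimethyl-9-(4-methylbenzenesulfonyl)-9-[(1S)-2,6,6-trimethylcyclohex-2-en-1-yl]nona-2,6-dien-1-yl]oxy}dimethylsilane (both C9 epimers), via lithiated sulfone 18 (not isolated)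
Conditions: n-BuLi, THF, −78 °C; then 17, THF–DMPU, −78 to −20 °C
Reagents that add atoms: none
Why: Alkylation of an alpha-sulfonyl carbanion with a primary allylic bromide (Julia-type fragment coupling used for isoprenoid chains) should occur by SN2 attack at the CH2Br carbon, keeping both E alkenes and not involving the ring stereocentre; the new sulfone-bearing stereocentre is irrelevant because it is removed next.

Step 11
Reactants: 19 tert-butyl{[(2E,6E)-3,7-dimethyl-9-(4-methylbenzenesulfonyl)-9-[(1S)-2,6,6-trimethylcyclohex-2-en-1-yl]nona-2,6-dien-1-yl]oxy}dimethylsilane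
Product: 20 tert-butyl{[(2E,6E)-3,7-dimethyl-9-[(1S)-2,6,6-trimethylcyclohex-2-en-1-yl]nona-2,6-dien-1-yl]oxy}dimethylsilane
Conditions: Na/Hg (6% Na), MeOH–THF, −20 °C
Reagents that add atoms: none
Why: Reductive desulfonylation by electron transfer from sodium amalgam should cleave the C–S bond and protonate the resulting carbanion from methanol, while isolated trisubstituted alkenes and the allylic silyl ether are inert to this mild reductant.

Step 12
Reactants: 20 tert-butyl{[(2E,6E)-3,7-dimethyl-9-[(1S)-2,6,6-trimethylcyclohex-2-en-1-yl]nona-2,6-dien-1-yl]oxy}dimethylsilane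
Product: 21 (2E,6E)-3,7-dimethyl-9-[(1S)-2,6,6-trimethylcyclohex-2-en-1-yl]nona-2,6-dien-1-ol
Conditions: Bu4NF, THF, 0 °C to rt
Reagents that add atoms: none
Why: Fluoride-mediated silyl ether cleavage (driven by the Si–F bond) under essentially neutral conditions avoids acid-promoted migration of the ring double bond.

Step 13
Reactants: 21 (2E,6E)-3,7-dimethyl-9-[(1S)-2,6,6-trimethylcyclohex-2-en-1-yl]nona-2,6-dien-1-ol; 22 α-linolenic acid, (9Z,12Z,15Z)-octadeca-9,12,15-trienoic acid
Product: 23 (2E,6E)-3,7-dimethyl-9-[(1S)-2,6,6-trimethylcyclohex-2-en-1-yl]nona-2,6-dien-1-yl (9Z,12Z,15Z)-octadeca-9,12,15-trienoate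
Conditions: DCC, DMAP (cat.), CH2Cl2, 0 °C to rt, argon, dark
Reagents that add atoms: none
Why: Steglich esterification of a primary allylic alcohol under mild neutral conditions is chosen so that the skipped all-cis triene of the acid is neither isomerised nor oxidised and no allylic ionisation occurs.

**Compound list**

1 | 2-methylpentan-3-one | CCC(=O)C(C)C | starting material
2 | methyl prop-2-enoate (methyl acrylate) | C=CC(=O)OC | starting material
3 | methyl 4,4-dimethyl-5-oxoheptanoate | CCC(=O)C(C)(C)CCC(=O)OC | intermediate (not isolated)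
4 | 2,4,4-trimethylcyclohexane-1,3-dione | CC1C(=O)CCC(C)(C)C1=O | intermediate
5 | 3-(2-methylpropoxy)-2,6,6-trimethylcyclohex-2-en-1-one | CC(C)COC1=C(C)C(=O)C(C)(C)CC1 | intermediate
6 | 3-(2-methylpropoxy)-2,6,6-trimethylcyclohex-2-en-1-ol (racemic) | CC(C)COC1=C(C)C(O)C(C)(C)CC1 | intermediate (not isolated)
7 | 2,4,4-trimethylcyclohex-2-en-1-one | CC1=CC(C)(C)CCC1=O | intermediate
8 | (1R)-2,4,4-trimethylcyclohex-2-en-1-ol | O[C@@H]1CCC(C)(C)C=C1C | intermediate
9 | 2-(4-methylbenzenesulfonyl)acetic acid | Cc1ccc(cc1)S(=O)(=O)CC(=O)O | starting material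
10 | (1R)-2,4,4-trimethylcyclohex-2-en-1-yl 2-(4-methylbenzenesulfonyl)acetate | Cc1ccc(cc1)S(=O)(=O)CC(=O)O[C@@H]1CCC(C)(C)C=C1C | intermediate
11 | {[2-(4-methylbenzenesulfonyl)-1-{[(1R)-2,4,4-trimethylcyclohex-2-en-1-yl]oxy}ethenyl]oxy}trimethylsilane | Cc1ccc(cc1)S(=O)(=O)C=C(O[Si](C)(C)C)O[C@@H]1CCC(C)(C)C=C1C | intermediate (not isolated)
12 | trimethylsilyl 2-(4-methylbenzenesulfonyl)-2-[(1S)-2,6,6-trimethylcyclohex-2-en-1-yl]acetate | Cc1ccc(cc1)S(=O)(=O)C(C(=O)O[Si](C)(C)C)[C@@H]1C(C)=CCCC1(C)C | intermediate (not isolated)
13 | 1-methyl-4-{[(1S)-2,6,6-trimethylcyclohex-2-en-1-yl]methanesulfonyl}benzene | Cc1ccc(cc1)S(=O)(=O)C[C@@H]1C(C)=CCCC1(C)C | intermediate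
14 | geraniol, (2E)-3,7-dimethylocta-2,6-dien-1-ol | OC/C=C(\C)CCC=C(C)C | starting material
15 | tert-butyl{[(2E)-3,7-dimethylocta-2,6-dien-1-yl]oxy}dimethylsilane | CC(C)(C)[Si](C)(C)OC/C=C(\C)CCC=C(C)C | intermediate
16 | (2E,6E)-8-{[tert-butyl(dimethyl)silyl]oxy}-2,6-dimethylocta-2,6-dien-1-ol | CC(C)(C)[Si](C)(C)OC/C=C(\C)CC/C=C(\C)CO | intermediate
17 | tert-butyl{[(2E,6E)-8-bromo-3,7-dimethylocta-2,6-dien-1-yl]oxy}dimethylsilane | CC(C)(C)[Si](C)(C)OC/C=C(\C)CC/C=C(\C)CBr | intermediate
18 | [(4-methylbenzenesulfonyl)[(1S)-2,6,6-trimethylcyclohex-2-en-1-yl]methyl]lithium | [Li]C(S(=O)(=O)c1ccc(C)cc1)[C@@H]1C(C)=CCCC1(C)C | intermediate (not isolated)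
19 | tert-butyl{[(2E,6E)-3,7-dimethyl-9-(4-methylbenzenesulfonyl)-9-[(1S)-2,6,6-trimethylcyclohex-2-en-1-yl]nona-2,6-dien-1-yl]oxy}dimethylsilane (both C9 epimers) | CC(C)(C)[Si](C)(C)OC/C=C(\C)CC/C=C(\C)CC(S(=O)(=O)c1ccc(C)cc1)[C@@H]1C(C)=CCCC1(C)C | intermediate
20 | tert-butyl{[(2E,6E)-3,7-dimethyl-9-[(1S)-2,6,6-trimethylcyclohex-2-en-1-yl]nona-2,6-dien-1-yl]oxy}dimethylsilane | CC(C)(C)[Si](C)(C)OC/C=C(\C)CC/C=C(\C)CC[C@@H]1C(C)=CCCC1(C)C | intermediate
21 | (2E,6E)-3,7-dimethyl-9-[(1S)-2,6,6-trimethylcyclohex-2-en-1-yl]nona-2,6-dien-1-ol | OC/C=C(\C)CC/C=C(\C)CC[C@@H]1C(C)=CCCC1(C)C | intermediate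
22 | α-linolenic acid, (9Z,12Z,15Z)-octadeca-9,12,15-trienoic acid | CC/C=C\C/C=C\C/C=C\CCCCCCCC(=O)O | starting material
23 | (2E,6E)-3,7-dimethyl-9-[(1S)-2,6,6-trimethylcyclohex-2-en-1-yl]nona-2,6-dien-1-yl (9Z,12Z,15Z)-octadeca-9,12,15-trienoate | CC/C=C\C/C=C\C/C=C\CCCCCCCC(=O)OC/C=C(\C)CC/C=C(\C)CC[C@@H]1C(C)=CCCC1(C)C | target

**Step count and risks**

Total step count: 13. Longest linear sequence: 10 steps (steps 1–6 and 10–13, from 1 and 2); the side-chain branch (steps 7–9) joins at step 10.

Steps most likely to fail:

Risk 1 (step 6). The sigmatropic shift has to form a bond at a ring carbon flanked by the quaternary C6. It may be slower than thermal elimination or ionisation of the allylic ester, and any ionisation–recombination pathway would erode the transfer of chirality. The fallback sets out from 8 and comes back at 13. Alcohol 8 would be O-alkylated (KH, Bu3SnCH2I, THF) to tributyl({[(1R)-2,4,4-trimethylcyclohex-2-en-1-yl]oxy}methyl)stannane F1. Tin–lithium exchange (n-BuLi, THF, −78 °C) should trigger the Still–Wittig [2,3]-shift, again suprafacial, to [(1S)-2,6,6-trimethylcyclohex-2-en-1-yl]methanol F2. Thioetherification with di-p-tolyl disulfide and PBu3 would give 1-methyl-4-({[(1S)-2,6,6-trimethylcyclohex-2-en-1-yl]methyl}sulfanyl)benzene F3, and oxidation at sulfur (H2O2, cat. (NH4)6Mo7O24·4H2O, EtOH) would return to 13.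

Risk 2 (step 1). Michael addition through the less hindered ethyl-side enolate and anionic oligomerisation of the acrylate could consume material before the thermodynamic funnel operates. The fallback sets out from 1 and comes back at 4, and separates the two bond formations. Ketone 1 would be converted under equilibrating conditions (TMSCl, NaI, Et3N, MeCN) into the more substituted enol ether trimethyl[(2-methylpent-2-en-3-yl)oxy]silane F4, purified by distillation. TiCl4-promoted Mukaiyama–Michael addition of F4 to 2 (CH2Cl2, −78 °C) would give keto ester 3, now isolated, and a separate Claisen cyclisation (KOt-Bu, THF; then HCl) would close the same C2–C3 bond to give 4.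

Risk 3 (step 4). Insufficient facial discrimination between the alkenyl and methylene flanks of the ketone would lower the enantiomeric purity, which the stereospecific shift of step 6 passes on unchanged. The fallback sets out from 7 and comes back at 8. Luche reduction (NaBH4, CeCl3·7H2O, MeOH) would give racemic 2,4,4-trimethylcyclohex-2-en-1-ol F5. Lipase-catalysed kinetic resolution (immobilised Candida antarctica lipase B, vinyl acetate) is expected to acylate the (R)-enantiomer to (1R)-2,4,4-trimethylcyclohex-2-en-1-yl acetate F6, which is separated from the unreacted (S)-alcohol. Methanolysis (K2CO3, MeOH) would then give 8.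

Further compounds
F1 | step 6 | tributyl({[(1R)-2,4,4-trimethylcyclohex-2-en-1-yl]oxy}methyl)stannane | CCCC[Sn](CCCC)(CCCC)CO[C@@H]1CCC(C)(C)C=C1C
F2 | step 6 | [(1S)-2,6,6-trimethylcyclohex-2-en-1-yl]methanol | OC[C@@H]1C(C)=CCCC1(C)C
F3 | step 6 | 1-methyl-4-({[(1S)-2,6,6-trimethylcyclohex-2-en-1-yl]methyl}sulfanyl)benzene | Cc1ccc(cc1)SC[C@@H]1C(C)=CCCC1(C)C
F4 | step 1 | trimethyl[(2-methylpent-2-en-3-yl)oxy]silane | CCC(O[Si](C)(C)C)=C(C)C
F5 | step 4 | 2,4,4-trimethylcyclohex-2-en-1-ol (racemic) | OC1CCC(C)(C)C=C1C
F6 | step 4 | (1R)-2,4,4-trimethylcyclohex-2-en-1-yl acetate | CC(=O)O[C@@H]1CCC(C)(C)C=C1C
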